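| setting | autumn | summer | alpha | epsilon |
|---|---|---|---|---|
| electrophile | 0.20 M | 0.20 M | 0.20 M | 0.20 M |
| nucleophile | 0.22 M | 0.28 M | 0.180 M | 0.230 M |
| solid base | 0.30 M | 0.30 M | 0.300 M | 0.300 M |
| remark | run made earlier | run made earlier |  |  |
| time |  |  | 8.0 d | 8.0 d |

| run | time / d | electrophile / % | product / % |
|---|---|---|---|
| autumn | 1.04 | 42.2 | 57.9 |
| autumn | 2.08 | 36.2 | 63.8 |
| autumn | 3.00 | 31.9 | 68.4 |
| autumn | 4.00 | 28.4 | 72.2 |
| summer | 1.04 | 29.5 | 70.7 |
| summer | 2.08 | 22.3 | 77.8 |
| summer | 3.00 | 18.8 | 81.2 |
| summer | 4.00 | 15.0 | 85.5 |

(readings scatter by 0.3 percentage points)

- solid, in amounts per volume of the solution: solid base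
- at the start none of the solid base is in solution

- part of the electrophile that has reacted at the end, alpha
- part of the electrophile that has reacted at the end, epsilon
- what raising the concentration of nucleophile from its lowest to its highest value here does to the part of the electrophile that has reacted (changes below 5 percentage points count as none) (it falls / no change / it rises)

**Two jobs.** The nucleophile, I suppose, does two jobs: it makes product, and it takes up the acid set free in a proton transfer that I treat as instantaneous. Until base helps, each product then costs two nucleophile. For alpha this gives 45.0%, and for epsilon 57.5%. I call this conversion, half the charged [nucleophile] over the charged [electrophile], the burst floor. The autumn floor is 55.0% against 57.9% read at 1.04 d, and the summer floor is 70.0% against 70.7%.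

**Upper bound.** In alpha the nucleophile is the limiting reagent, with 0.180 M against 0.20 M, so its ceiling is 90.0%. Epsilon, with 0.230 M, has the electrophile as its limit.

**Tighter bracket.** I read the gain above the floor as the base's credit. At 4.00 d it is 17 percentage points in autumn and 15 points in summer, close despite different nucleophile. If the credit stopped growing at the smaller value, alpha would reach 60.0% and epsilon 72.5%. If autumn's last pace, 8.4 points from 2.08 d on, held to 8.0 d, they would reach 79.7% and 92.2%. With equal credit, the rise across the two flasks is the floors' difference, 13 points.

**The forecast.** The forecast, “assuming the slow phase persists”, gives 73% and 84.5%, inside my brackets, and says it rises.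

**The flask.** Alpha gives 71.9% and epsilon 83.8%. From the lowest to the highest nucleophile, it rises, and the change is 12 points.

    nucleophile + acid set free ⇌ protonated nucleophile, settled at all times (K = 33000 /M)
    solid base ⇌ free base, rate k2*(cs2 - [free base]) while solid is left; crystals form when [free base] > cs2 (solubility = 22.0 mM, k = 0.0530 /h)
    electrophile + nucleophile → acid set free + product (k = 0.780 /M/h)
    free base ⇌ dormant form (K = 16.0, k = 0.0310 /h)
    acid set free + free base ⇌ salt of the base, settled at all times (K = 32000 /M)

**What stands.** In alpha the making of product alone, with the other concentrations as charged, gives the electrophile a half-life of 0.21 d, shorter than 8.0 d, yet 28% of the electrophile stands at 8.00 d beside 1.8% of the nucleophile. Alpha lies 27 points above its floor of 45.0%, and half its 0.110 M salt of the base over the charged [electrophile] comes to 27 points. The neighbour of alpha charged with 0.34 M electrophile has a floor of 26.5% and gives 46.9%, which is 20 points above it, and the same share of its 0.140 M salt of the base comes to 21 points.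

Readings and results are simulated from invented constants, noise included.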